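**Plan**

- Retrosynthesis (daucane numbering, see remark): the angelate on O‑10 and the anisate on O‑6 are removed first. Then C‑8–C‑9 and C‑6–C‑7 of the seven‑membered ring are cut together, as a (3+2) cycloaddition of 2‑methoxypropene to a cyclic carbonyl ylide. Last, C‑4–isopropyl, C‑5–C‑6 and C‑1–C‑10 are cut back to 3‑methylcyclopent‑2‑en‑1‑one.
- Enabling feature: O‑6 and the C‑10 carbonyl lie 1,4 across the seven‑membered ring. O‑6 can therefore be the oxygen of a six‑membered carbonyl ylide (C‑9, O, C‑6, C‑5, C‑1, C‑10) made from a C‑1 diazoacetyl arm and a C‑5 formyl arm that stand trans on the cyclopentane (ring B, C‑1 to C‑5). The ylide termini C‑9 and C‑6 are the two atoms that must be joined to C‑8 and C‑7.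
- Forward order: ring B is functionalised first; the seven‑membered ring then arises in the cycloaddition as an oxygen‑bridged bicycle. The bridge (temporary ring) is cut with SmI2 and the methoxy group is later eliminated to place the 8,9‑alkene.
- Stereochemistry: C‑1 from the chiral copper catalyst; C‑5 and C‑4 by substrate control on the cyclopentanone; C‑6 by hydroxyl‑directed reduction from the C‑4 OH; C‑10 by hydride attack anti to CH3‑15 followed by Mitsunobu inversion with angelic acid.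

Key step: step 8

Remark: names of bicyclic compounds use daucane numbering (C‑1 ring‑fusion carbon bearing CH3‑15; C‑2, C‑3 ring B CH2; C‑4 C(OH)iPr; C‑5 ring‑fusion CH; C‑6 CH–O‑anisoyl; C‑7 CH2; C‑8 C–CH3; C‑9 =CH; C‑10 CH–O‑angeloyl), with CH3‑15 β and H‑5 α throughout. The ester alkene in the target SMILES is Z, i.e. an angelate.

**Step 1**
Reactants: 1 3‑methylcyclopent‑2‑en‑1‑one; 2 isopropenylmagnesium bromide; 3 formaldehyde (gas, from cracked paraformaldehyde)
Product: 5 (2S,3S)‑2‑(hydroxymethyl)‑3‑methyl‑3‑(prop‑1‑en‑2‑yl)cyclopentan‑1‑one, via aluminium enolate 4 (not isolated)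
Conditions: 2, Me2AlCl, Et2O, 0 °C; then 1, CuO2CC4H3S (copper thiophene‑2‑carboxylate, 10 mol %), chiral SimplePhos‑type aminophosphine (enantiomer giving 3S), −30 °C; then 3, −40 °C; aq. KNaC4H4O6
Reagents that add atoms: none
Why: Copper‑catalysed enantioselective conjugate addition of an alkenylalane to a β‑substituted enone should set the quaternary C‑1 under catalyst control, and the regiodefined aluminium enolate should be hydroxymethylated (aldol trapping) anti to the larger isopropenyl group, placing CH2OH cis to the methyl group.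

**Step 2**
Reactants: 5 (2S,3S)‑2‑(hydroxymethyl)‑3‑methyl‑3‑(prop‑1‑en‑2‑yl)cyclopentan‑1‑one
Product: 6 (2S,3S)‑3‑methyl‑3‑(prop‑1‑en‑2‑yl)‑2‑{[(triethylsilyl)oxy]methyl}cyclopentan‑1‑one
Conditions: Et3SiCl, imidazole, CH2Cl2, 0 °C
Reagents that add atoms: chlorotriethylsilane CC[Si](Cl)(CC)CC
Why: Imidazole‑mediated silylation of the primary alcohol masks the β‑hydroxy ketone against retro‑aldol and dehydration before the organometallic step.

**Step 3**
Reactants: 6 (2S,3S)‑3‑methyl‑3‑(prop‑1‑en‑2‑yl)‑2‑{[(triethylsilyl)oxy]methyl}cyclopentan‑1‑one; 7 isopropylmagnesium chloride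
Product: 8 (1R,2S,3S)‑3‑methyl‑1‑(propan‑2‑yl)‑3‑(prop‑1‑en‑2‑yl)‑2‑{[(triethylsilyl)oxy]methyl}cyclopentan‑1‑ol
Conditions: 7, CeCl3 (anhydrous), THF, −78 °C
Reagents that add atoms: none
Why: CeCl3‑mediated Grignard addition suppresses enolisation of the hindered ketone; the isopropyl group should enter anti to the adjacent CH2OSi arm, so the tertiary OH (C‑4) ends cis to that arm and to the methyl group.

**Step 4**
Reactants: 8 (1R,2S,3S)‑3‑methyl‑1‑(propan‑2‑yl)‑3‑(prop‑1‑en‑2‑yl)‑2‑{[(triethylsilyl)oxy]methyl}cyclopentan‑1‑ol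
Product: 9 1‑[(1S,2S,3R)‑3‑hydroxy‑1‑methyl‑3‑(propan‑2‑yl)‑2‑{[(triethylsilyl)oxy]methyl}cyclopentyl]ethan‑1‑one
Conditions: O3, CH2Cl2–MeOH, −78 °C; then Me2S
Reagents that add atoms: ozone [O-][O+]=O
Why: Ozonolysis with reductive work‑up cleaves the only alkene and turns the isopropenyl group into the acetyl group (C‑10, C‑9).

**Step 5**
Reactants: 9 1‑[(1S,2S,3R)‑3‑hydroxy‑1‑methyl‑3‑(propan‑2‑yl)‑2‑{[(triethylsilyl)oxy]methyl}cyclopentyl]ethan‑1‑one
Product: 11 2‑diazo‑1‑[(1S,2S,3R)‑3‑hydroxy‑1‑methyl‑3‑(propan‑2‑yl)‑2‑{[(triethylsilyl)oxy]methyl}cyclopentyl]ethan‑1‑one, via trifluoroacetyl ketone 10 (not isolated)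
Conditions: LiN(SiMe3)2 (2.2 equiv), THF, −78 °C; CF3CO2CH2CF3; then MeSO2N3, Et3N, H2O, MeCN, rt
Reagents that add atoms: methanesulfonyl azide CS(=O)(=O)N=[N+]=[N-]
Why: Detrifluoroacetylative diazo transfer (Claisen trifluoroacetylation of the methyl ketone enolate, then Regitz‑type transfer from the sulfonyl azide) should give the terminal α‑diazo ketone, the ketone having only one enolisable side.

**Step 6**
Reactants: 11 2‑diazo‑1‑[(1S,2S,3R)‑3‑hydroxy‑1‑methyl‑3‑(propan‑2‑yl)‑2‑{[(triethylsilyl)oxy]methyl}cyclopentyl]ethan‑1‑one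
Product: 12 2‑diazo‑1‑[(1S,2S,3R)‑3‑hydroxy‑2‑(hydroxymethyl)‑1‑methyl‑3‑(propan‑2‑yl)cyclopentyl]ethan‑1‑one
Conditions: Bu4NF, AcOH, THF, 0 °C
Reagents that add atoms: none
Why: Buffered fluoride desilylation frees the primary alcohol without touching the acid‑sensitive, base‑stable diazo ketone.

**Step 7**
Reactants: 12 2‑diazo‑1‑[(1S,2S,3R)‑3‑hydroxy‑2‑(hydroxymethyl)‑1‑methyl‑3‑(propan‑2‑yl)cyclopentyl]ethan‑1‑one
Product: 13 (1R,2S,5R)‑2‑(2‑diazoacetyl)‑5‑hydroxy‑2‑methyl‑5‑(propan‑2‑yl)cyclopentane‑1‑carbaldehyde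
Conditions: Dess–Martin periodinane, pyridine, CH2Cl2, 0 °C; used at once
Reagents that add atoms: none
Why: Dess–Martin oxidation under buffered neutral conditions should give the aldehyde without epimerising C‑5 or dehydrating the β‑hydroxy aldehyde; the tertiary alcohol and diazo ketone are inert.

**Step 8**
Reactants: 13 (1R,2S,5R)‑2‑(2‑diazoacetyl)‑5‑hydroxy‑2‑methyl‑5‑(propan‑2‑yl)cyclopentane‑1‑carbaldehyde; 14 2‑methoxypropene
Product: 16 6β,9β‑epoxy‑4β‑hydroxy‑8‑methoxydaucan‑10‑one, via carbonyl ylide 15 (not isolated)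
Conditions: Rh2(OAc)4 (2 mol %), 14 (10 equiv), CH2Cl2, rt, slow addition of 13
Reagents that add atoms: none
Why: Rh2(OAc)4 turns the diazo ketone into a rhodium carbenoid at C‑9, which is captured by the C‑6 formyl oxygen to close a six‑membered cyclic carbonyl ylide (C‑9, O, C‑6, C‑5, C‑1, C‑10); this 1,3‑dipole adds 2‑methoxypropene across C‑9 and C‑6 in a concerted suprafacial (3+2) cycloaddition that forms C‑8–C‑9 and C‑6–C‑7 together. The closest known reaction type is the tandem carbonyl‑ylide formation/dipolar cycloaddition of δ‑oxo‑α‑diazo ketones with enol ethers. The ylide ring closes by O‑attack on the carbenoid in a six‑membered mode, and the cycloaddition closes the seven‑membered carbocycle and an oxolane at once as an 8‑oxabicyclo[3.2.1]octanone. C‑6 and C‑9 are set by approach of the alkene to the ylide face anti to the pseudo‑axial CH3‑15 (oxygen bridge syn to CH3‑15); C‑6 is reset in steps 10–11 and the C‑8 epimers converge in step 12. The step needs regioselectivity (methoxy‑bearing carbon to C‑9) and chemoselectivity (ylide formation before cyclopropanation of the enol ether or O–H insertion). The first should follow from pairing the nucleophilic CH2 terminus of the enol ether with the oxocarbenium‑like, formyl‑derived C‑6 terminus of the acyl‑stabilised ylide, the second from the six‑membered intramolecular capture and from the tertiary OH lying trans to the diazoacetyl arm on ring B.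

**Step 9**
Reactants: 16 6β,9β‑epoxy‑4β‑hydroxy‑8‑methoxydaucan‑10‑one
Product: 17 4β,6β‑dihydroxy‑8‑methoxydaucan‑10‑one
Conditions: SmI2 (2.2 equiv), THF–MeOH, −78 °C
Reagents that add atoms: none
Why: Samarium diiodide reduction of the α‑alkoxy ketone (ketyl formation, cleavage of the C‑9–O bond, protonation of the samarium enolate at low temperature) should open the oxygen bridge, leaving the oxygen on C‑6 and a CH2 at C‑9.

**Step 10**
Reactants: 17 4β,6β‑dihydroxy‑8‑methoxydaucan‑10‑one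
Product: 18 4β‑hydroxy‑8‑methoxydaucane‑6,10‑dione
Conditions: Dess–Martin periodinane, pyridine, CH2Cl2, 0 °C
Reagents that add atoms: none
Why: Dess–Martin oxidation of the only secondary alcohol under neutral conditions gives the 6,10‑dione and erases the C‑6 configuration left by the cycloaddition.

**Step 11**
Reactants: 18 4β‑hydroxy‑8‑methoxydaucane‑6,10‑dione
Product: 19 4β,6α‑dihydroxy‑8‑methoxydaucan‑10‑one
Conditions: Me4NBH(OAc)3, AcOH–MeCN, −20 °C
Reagents that add atoms: none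
Why: Evans–Saksena hydroxyl‑directed reduction: the C‑4 OH, cis to C‑6 on ring B, should bind the acetoxyborohydride and deliver hydride to C‑6 on the side of C‑4, giving the 6α‑alcohol; the C‑10 ketone has no neighbouring OH and should not be reduced.

**Step 12**
Reactants: 19 4β,6α‑dihydroxy‑8‑methoxydaucan‑10‑one; 20 4‑methoxybenzoyl chloride
Product: 22 4β‑hydroxy‑6α‑(4‑methoxybenzoyloxy)dauc‑8‑en‑10‑one, via anisate 21 (not isolated)
Conditions: 20, DMAP, pyridine, CH2Cl2, 0 °C to rt; then DBU, 0 °C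
Reagents that add atoms: none
Why: DMAP‑catalysed acylation of the secondary 6α‑OH (the tertiary OH is inert) is followed by E1cB loss of methanol from the β‑methoxy ketone; only the C‑8/C‑9 alkene can form because C‑9 is the sole enolisable position of the C‑10 ketone.

**Step 13**
Reactants: 22 4β‑hydroxy‑6α‑(4‑methoxybenzoyloxy)dauc‑8‑en‑10‑one
Product: 23 6α‑(4‑methoxybenzoyloxy)dauc‑8‑ene‑4β,10β‑diol
Conditions: NaBH4, CeCl3·7H2O, MeOH, −78 °C
Reagents that add atoms: none
Why: Luche 1,2‑reduction of the enone; hydride should add anti to the pseudo‑axial CH3‑15 on the neighbouring quaternary carbon, giving the 10β‑alcohol (OH cis to CH3‑15), as in reductions of 17‑oxo steroids.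

**Step 14**
Reactants: 23 6α‑(4‑methoxybenzoyloxy)dauc‑8‑ene‑4β,10β‑diol; 24 angelic acid
Product: 25 10α‑angeloyloxy‑6α‑(4‑methoxybenzoyloxy)dauc‑8‑en‑4β‑ol (target)
Conditions: 24, PPh3, DIAD, toluene, 0 °C to rt
Reagents that add atoms: none
Why: Mitsunobu esterification should install the angelate with SN2 inversion at C‑10 (10β‑OH to 10α‑ester) under neutral conditions that leave the Z‑acid unisomerised; SN2′ attack is disfavoured by the fully substituted C‑8.

**Compound list**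

1 | 3‑methylcyclopent‑2‑en‑1‑one | CC1=CC(=O)CC1 | starting material
2 | isopropenylmagnesium bromide | C=C(C)[Mg]Br | starting material
3 | formaldehyde | C=O | starting material
4 | dimethylaluminium enolate of (S)‑3‑methyl‑3‑(prop‑1‑en‑2‑yl)cyclopentanone | C[Al](C)OC1=C[C@](C(C)=C)(C)CC1 | intermediate
5 | (2S,3S)‑2‑(hydroxymethyl)‑3‑methyl‑3‑(prop‑1‑en‑2‑yl)cyclopentan‑1‑one | OC[C@@H]1[C@](C(C)=C)(C)CCC1=O | intermediate
6 | (2S,3S)‑3‑methyl‑3‑(prop‑1‑en‑2‑yl)‑2‑{[(triethylsilyl)oxy]methyl}cyclopentan‑1‑one | CC[Si](CC)(CC)OC[C@@H]1[C@](C(C)=C)(C)CCC1=O | intermediate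
7 | isopropylmagnesium chloride | CC(C)[Mg]Cl | starting material
8 | (1R,2S,3S)‑3‑methyl‑1‑(propan‑2‑yl)‑3‑(prop‑1‑en‑2‑yl)‑2‑{[(triethylsilyl)oxy]methyl}cyclopentan‑1‑ol | CC[Si](CC)(CC)OC[C@@H]1[C@](C(C)=C)(C)CC[C@@]1(O)C(C)C | intermediate
9 | 1‑[(1S,2S,3R)‑3‑hydroxy‑1‑methyl‑3‑(propan‑2‑yl)‑2‑{[(triethylsilyl)oxy]methyl}cyclopentyl]ethan‑1‑one | CC[Si](CC)(CC)OC[C@@H]1[C@](C(C)=O)(C)CC[C@@]1(O)C(C)C | intermediate
10 | 4,4,4‑trifluoro‑1‑[(1S,2S,3R)‑3‑hydroxy‑1‑methyl‑3‑(propan‑2‑yl)‑2‑{[(triethylsilyl)oxy]methyl}cyclopentyl]butane‑1,3‑dione | CC[Si](CC)(CC)OC[C@@H]1[C@](C(=O)CC(=O)C(F)(F)F)(C)CC[C@@]1(O)C(C)C | intermediate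
11 | 2‑diazo‑1‑[(1S,2S,3R)‑3‑hydroxy‑1‑methyl‑3‑(propan‑2‑yl)‑2‑{[(triethylsilyl)oxy]methyl}cyclopentyl]ethan‑1‑one | CC[Si](CC)(CC)OC[C@@H]1[C@](C(=O)C=[N+]=[N-])(C)CC[C@@]1(O)C(C)C | intermediate
12 | 2‑diazo‑1‑[(1S,2S,3R)‑3‑hydroxy‑2‑(hydroxymethyl)‑1‑methyl‑3‑(propan‑2‑yl)cyclopentyl]ethan‑1‑one | OC[C@@H]1[C@](C(=O)C=[N+]=[N-])(C)CC[C@@]1(O)C(C)C | intermediate
13 | (1R,2S,5R)‑2‑(2‑diazoacetyl)‑5‑hydroxy‑2‑methyl‑5‑(propan‑2‑yl)cyclopentane‑1‑carbaldehyde | O=C[C@@H]1[C@](C(=O)C=[N+]=[N-])(C)CC[C@@]1(O)C(C)C | intermediate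
14 | 2‑methoxypropene | COC(C)=C | starting material
15 | six‑membered cyclic carbonyl ylide fused to ring B (C‑9, O, C‑6, C‑5, C‑1, C‑10) | [O-]C1=C[O+]=C[C@@H]2[C@]1(C)CC[C@@]2(O)C(C)C | intermediate
16 | 6β,9β‑epoxy‑4β‑hydroxy‑8‑methoxydaucan‑10‑one (C‑8 epimers possible; methoxy exo drawn) | O=C1[C@H]2O[C@H](C[C@]2(C)OC)[C@@H]3[C@]1(C)CC[C@@]3(O)C(C)C | intermediate
17 | 4β,6β‑dihydroxy‑8‑methoxydaucan‑10‑one | O=C1C[C@@](C)(OC)C[C@@H](O)[C@@H]2[C@]1(C)CC[C@@]2(O)C(C)C | intermediate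
18 | 4β‑hydroxy‑8‑methoxydaucane‑6,10‑dione | O=C1C[C@@](C)(OC)CC(=O)[C@@H]2[C@]1(C)CC[C@@]2(O)C(C)C | intermediate
19 | 4β,6α‑dihydroxy‑8‑methoxydaucan‑10‑one | O=C1C[C@@](C)(OC)C[C@H](O)[C@@H]2[C@]1(C)CC[C@@]2(O)C(C)C | intermediate
20 | 4‑methoxybenzoyl chloride | COc1ccc(cc1)C(=O)Cl | starting material
21 | 4β‑hydroxy‑8‑methoxy‑6α‑(4‑methoxybenzoyloxy)daucan‑10‑one | O=C1C[C@@](C)(OC)C[C@H](OC(=O)c2ccc(OC)cc2)[C@@H]3[C@]1(C)CC[C@@]3(O)C(C)C | intermediate
22 | 4β‑hydroxy‑6α‑(4‑methoxybenzoyloxy)dauc‑8‑en‑10‑one | O=C1C=C(C)C[C@H](OC(=O)c2ccc(OC)cc2)[C@@H]3[C@]1(C)CC[C@@]3(O)C(C)C | intermediate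
23 | 6α‑(4‑methoxybenzoyloxy)dauc‑8‑ene‑4β,10β‑diol | O[C@H]1C=C(C)C[C@H](OC(=O)c2ccc(OC)cc2)[C@@H]3[C@]1(C)CC[C@@]3(O)C(C)C | intermediate
24 | angelic acid, (2Z)‑2‑methylbut‑2‑enoic acid | C/C=C(/C)C(=O)O | starting material
25 | 10α‑angeloyloxy‑6α‑(4‑methoxybenzoyloxy)dauc‑8‑en‑4β‑ol (CNP0168729.1) | C/C=C(/C)C(=O)O[C@@H]1C=C(C)C[C@H](OC(=O)c2ccc(OC)cc2)[C@@H]2[C@]1(C)CC[C@@]2(O)C(C)C | target

Total step count: 14. Longest linear sequence: 14 steps (from 1).

**Steps most likely to fail**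

Step 8. The carbenoid may cyclopropanate the enol ether, or the ylide may dimerise before it is trapped, and the regiochemistry of the dipolar addition may be incomplete.

Step 14. Substitution at the neopentyl allylic carbon may be slow, so that elimination, SN2′ attack or ester formation with retention through an acyloxyphosphonium ion competes. The fallback sets out from 22. A reagent‑controlled CBS reduction (2‑methyl‑CBS‑oxazaborolidine enantiomer chosen for β‑face hydride delivery, BH3·SMe2) replaces step 13 and gives the 10α‑alcohol F1. F1 is esterified with retention by the Yamaguchi mixed anhydride of angelic acid and 2,4,6‑trichlorobenzoyl chloride (Et3N, then DMAP, toluene), which keeps the Z geometry. This gives 25.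

Step 11. The hindered tertiary C‑4 OH may bind the borohydride too slowly, giving slow or undirected reduction with poor facial selectivity, or the β‑methoxy ketone may lose methanol in acetic acid. The fallback sets out from 17. DBU‑mediated loss of methanol gives the enone alcohol F2, which keeps the 6β‑OH set by the cycloaddition. Mitsunobu esterification with 4‑methoxybenzoic acid (PPh3, DIAD) then installs the anisate with inversion at C‑6. The route is rejoined at 22.

**Further compounds**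

F1 | step 14 | 6α‑(4‑methoxybenzoyloxy)dauc‑8‑ene‑4β,10α‑diol | O[C@@H]1C=C(C)C[C@H](OC(=O)c2ccc(OC)cc2)[C@@H]3[C@]1(C)CC[C@@]3(O)C(C)C
F2 | step 11 | 4β,6β‑dihydroxydauc‑8‑en‑10‑one | O=C1C=C(C)C[C@@H](O)[C@@H]2[C@]1(C)CC[C@@]2(O)C(C)C
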